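**Retrosynthetic overview**
1. The tropone ring is made last, by double condensation of a five-carbon bis-nucleophile (a β-keto ester CH2 and the γ-CH2 of a 2-alkylidenetetrahydrofuran) with methylglyoxal dimethyl acetal as the two-carbon bis-electrophile.
2. The bis-nucleophile comes from a spiro-γ-lactone and the dianion of methyl 3-oxopentanoate; the lactone carbonyl becomes the oxygen-bearing tropone carbon.
3. Key disconnection: spiro-lactone ⇒ exocyclic methylene + an acetamide α-carbon used with reversed polarity (acceptor/enolonium-type, delivered as the radical from 2-iodoacetamide); C–O closure then sets the spiro centre.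
4. The alkene comes from (S)-carvone: conjugate reduction, α'-methylenation, reductive Michael addition to tert-butyl acrylate (quaternary centre), hydration, Wittig.
5. Ring order: cyclohexane (from carvone) → spiro-lactone → dihydrofuran ring (2-alkylidenetetrahydrofuran) → tropone.

Assumption: operations telescoped without isolating an intermediate count as one step; locants in the Why lines follow the name of the compound concerned.

**Step 1**
Reactants: 1 (S)-(+)-carvone, (5S)-2-methyl-5-(prop-1-en-2-yl)cyclohex-2-en-1-one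
Product: 2 (2S,5S)-2-methyl-5-(prop-1-en-2-yl)cyclohexan-1-one (trans-dihydrocarvone; minor 2R epimer carried along)
Conditions: LiBH(s-Bu)3 (1.1 equiv), THF, −78 °C; then H2O
Reagents that add atoms: none
Why: Conjugate (1,4) hydride reduction of the enone by the bulky trialkylborohydride leaves the isopropenyl group untouched, and protonation of the enolate gives mainly the trans ketone; this enolisable methyl centre is fixed under thermodynamic control in step 5.

**Step 2**
Reactants: 2 (2S,5S)-2-methyl-5-(prop-1-en-2-yl)cyclohexan-1-one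
Product: 5 (2S,5R)-2-methyl-6-methylidene-5-(prop-1-en-2-yl)cyclohexan-1-one, via Mannich base 3 (not isolated), via ammonium iodide 4 (not isolated)
Conditions: LiN(i-Pr)2, THF, −78 °C; [Me2N=CH2]I, −78 → 0 °C; then MeI, Et2O, rt; then aq. NaHCO3, CH2Cl2, rt; used at once
Reagents that add atoms: N,N-dimethylmethyleneiminium iodide (Eschenmoser's salt), C=[N+](C)C.[I-]
Why: Kinetic deprotonation takes the less substituted C6 methylene, the enolate is aminomethylated (Mannich reaction with Eschenmoser's salt), and quaternisation followed by E1cB loss of trimethylamine gives the α-methylene ketone regiospecifically without touching C5.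

**Step 3**
Reactants: 5 (2S,5R)-2-methyl-6-methylidene-5-(prop-1-en-2-yl)cyclohexan-1-one; 6 tert-butyl acrylate
Product: 8 tert-butyl 3-[(1R,3S,6R)-1,3-dimethyl-2-oxo-6-(prop-1-en-2-yl)cyclohexyl]propanoate, via lithium enolate 7 (not isolated)
Conditions: LiBH(s-Bu)3 (1.05 equiv), THF, −78 °C; then 6, −78 → −20 °C; then H2O
Reagents that add atoms: none
Why: 1,4-Hydride addition to the exocyclic enone gives the tetrasubstituted enolate regiospecifically (no ring enone remains for a second Michael addition), and its Michael addition to the acrylate (reductive Michael reaction) occurs anti to the adjacent pseudoaxial isopropenyl group, so the new quaternary centre carries the propanoate chain trans to isopropenyl.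

**Step 4**
Reactants: 8 tert-butyl 3-[(1R,3S,6R)-1,3-dimethyl-2-oxo-6-(prop-1-en-2-yl)cyclohexyl]propanoate
Product: 9 tert-butyl 3-[(1R,3S,6S)-6-(2-hydroxypropan-2-yl)-1,3-dimethyl-2-oxocyclohexyl]propanoate
Conditions: Co(acac)2 (20 mol%), PhSiH3, O2 (1 atm), THF, rt
Reagents that add atoms: dioxygen, O=O
Why: Mukaiyama hydration (hydrogen-atom transfer from a cobalt hydride to the 1,1-disubstituted alkene, then trapping of the tertiary radical by O2) gives the Markovnikov tertiary alcohol and leaves ketone and ester alone; no stereocentre is formed.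

**Step 5**
Reactants: 9 tert-butyl 3-[(1R,3S,6S)-6-(2-hydroxypropan-2-yl)-1,3-dimethyl-2-oxocyclohexyl]propanoate
Product: 10 tert-butyl 3-[(1R,3S,6S)-6-(2-hydroxypropan-2-yl)-1,3-dimethyl-2-methylidenecyclohexyl]propanoate
Conditions: Ph3PCH3Br, KOt-Bu (3 equiv each), PhMe, 90 °C
Reagents that add atoms: methyltriphenylphosphonium bromide, C[P+](c1ccccc1)(c1ccccc1)c1ccccc1.[Br-]
Why: Wittig methylenation of the hindered ketone with excess ylide; under the basic conditions the α-methyl centre first equilibrates to the equatorial 3S epimer, which avoids a 1,3-diaxial methyl–methyl contact with the axial C1 methyl, and olefination then fixes it.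

**Step 6 (key step)**
Reactants: 10 tert-butyl 3-[(1R,3S,6S)-6-(2-hydroxypropan-2-yl)-1,3-dimethyl-2-methylidenecyclohexyl]propanoate; 11 2-iodoacetamide
Product: 14 tert-butyl 3-[(5S,6R,7S,10S)-7-(2-hydroxypropan-2-yl)-6,10-dimethyl-2-oxo-1-oxaspiro[4.5]decan-6-yl]propanoate, via iodo amide 12 (not isolated), via iminolactonium iodide 13 (not isolated)
Conditions: 11 (2.5 equiv), 4,4'-azobis(4-cyanopentanoic acid) (30 mol%), EtOH–H2O (1:1), 75 °C
Reagents that add atoms: water, O
Why: Iodine-atom-transfer radical addition–lactonisation of a 2-iodoalkanamide (Kharasch-type addition, a known γ-lactone synthesis): the acetamide α-carbon, normally an enolate nucleophile, acts as an enolonium-type acceptor in the form of the electrophilic carbamoylmethyl radical and bonds to the nucleophilic CH2 terminus of the alkene; the tertiary iodide then ionises, the amide oxygen closes the five-membered ring on the axial face anti to the axial C6 methyl (spiro centre 5S, also the thermodynamic epimer), and water hydrolyses the iminium to the lactone.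

**Step 7**
Reactants: 14 tert-butyl 3-[(5S,6R,7S,10S)-7-(2-hydroxypropan-2-yl)-6,10-dimethyl-2-oxo-1-oxaspiro[4.5]decan-6-yl]propanoate; 15 methyl 3-oxopentanoate
Product: 18 methyl (4E)-4-[(5S,6R,7S,10S)-6-(3-tert-butoxy-3-oxopropyl)-7-(2-hydroxypropan-2-yl)-6,10-dimethyl-1-oxaspiro[4.5]decan-2-ylidene]-3-oxopentanoate, via keto ester dianion 16 (not isolated), via hydroxy diketo ester 17 (not isolated)
Conditions: 15 (3 equiv), NaH then n-BuLi, THF, 0 °C; add 14, −78 → 0 °C; aq. HCl; then p-TsOH·H2O (5 mol%), 4 Å MS, CH2Cl2, rt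
Reagents that add atoms: none
Why: γ-Acylation of a β-keto ester dianion (Huckin–Weiler) by the lactone carbonyl, which is far more electrophilic than the hindered tert-butyl ester, releases the tertiary alkoxide without breaking the C–O bond at the spiro centre; acid then recloses it onto the new ketone and dehydrates to the conjugated E 2-alkylidenetetrahydrofuran (a vinylogous ester).

**Step 8**
Reactants: 18 methyl (4E)-4-[(5S,6R,7S,10S)-6-(3-tert-butoxy-3-oxopropyl)-7-(2-hydroxypropan-2-yl)-6,10-dimethyl-1-oxaspiro[4.5]decan-2-ylidene]-3-oxopentanoate; 19 1,1-dimethoxypropan-2-one (methylglyoxal dimethyl acetal)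
Product: 20 methyl 2-{(2E)-2-[(5S,6R,7S,10S)-6-(3-tert-butoxy-3-oxopropyl)-7-(2-hydroxypropan-2-yl)-6,10-dimethyl-1-oxaspiro[4.5]decan-2-ylidene]propanoyl}-4,4-dimethoxy-3-methylbut-2-enoate (E/Z mixture at the butenoate)
Conditions: TiCl4 (2 equiv), pyridine (4 equiv), THF, 0 °C → rt
Reagents that add atoms: none
Why: Lehnert-type Knoevenagel condensation of the β-keto ester methylene with the activated α,α-dialkoxy ketone; the acetal keeps the aldehyde carbon masked, so the most nucleophilic carbon bonds to the methyl-bearing carbonyl, and the E/Z mixture does not matter because the doubly activated alkene isomerises in step 9.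

**Step 9**
Reactants: 20 methyl 2-{(2E)-2-[(5S,6R,7S,10S)-6-(3-tert-butoxy-3-oxopropyl)-7-(2-hydroxypropan-2-yl)-6,10-dimethyl-1-oxaspiro[4.5]decan-2-ylidene]propanoyl}-4,4-dimethoxy-3-methylbut-2-enoate
Product: 23 3-[(2S,2'R,3'S,6'S)-3'-(2-hydroxypropan-2-yl)-6-(methoxycarbonyl)-2',5,6',8-tetramethyl-7-oxo-3,7-dihydrospiro[cyclohepta[b]furan-2,1'-cyclohexan]-2'-yl]propanoic acid (CNP0448476.1), via enal 21 (not isolated), via tropone tert-butyl ester 22 (not isolated)
Conditions: TFA–H2O (9:1), CH2Cl2, 0 °C → rt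
Reagents that add atoms: none
Why: Proposed new method: aqueous acid unmasks the aldehyde, the vinylogous ester tautomerises to its endocyclic enol ether whose β-carbon attacks the protonated aldehyde in a seven-membered vinylogous aldol (Prins-type) closure, dehydration gives the aromatic tropone as an irreversible sink, and the same acid cleaves the tert-butyl ester; the closest known reactions are the double aldol condensation of 1,2-dicarbonyl compounds with ketones flanked by two activated methylenes (classical tropone and benzotropone syntheses) and acid-mediated vinylogous Mukaiyama aldol cyclisations onto acetals; the spiro ether with equatorial neighbouring methyl is the thermodynamically preferred diastereomer, so reversible ionisation under acid should not erode it.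

**Compound list**
1 | (S)-(+)-carvone, (5S)-2-methyl-5-(prop-1-en-2-yl)cyclohex-2-en-1-one | O=C1C(C)=CC[C@H](C(C)=C)C1 | starting material
2 | (2S,5S)-2-methyl-5-(prop-1-en-2-yl)cyclohexan-1-one (major epimer shown) | O=C1[C@@H](C)CC[C@H](C(C)=C)C1 | intermediate
3 | (2S,5S)-6-[(dimethylamino)methyl]-2-methyl-5-(prop-1-en-2-yl)cyclohexan-1-one (C6 epimers) | O=C1[C@@H](C)CC[C@H](C(C)=C)C1CN(C)C | intermediate (not isolated)
4 | N,N,N-trimethyl-1-[(3S,6S)-3-methyl-2-oxo-6-(prop-1-en-2-yl)cyclohexyl]methanaminium iodide (C1 epimers) | O=C1[C@@H](C)CC[C@H](C(C)=C)C1C[N+](C)(C)C.[I-] | intermediate (not isolated)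
5 | (2S,5R)-2-methyl-6-methylidene-5-(prop-1-en-2-yl)cyclohexan-1-one | O=C1[C@@H](C)CC[C@H](C(C)=C)C1=C | intermediate
6 | tert-butyl acrylate | C=CC(=O)OC(C)(C)C | starting material
7 | lithium (3R,6S)-2,6-dimethyl-3-(prop-1-en-2-yl)cyclohex-1-en-1-olate | C[C@H]1CC[C@H](C(C)=C)C(C)=C1[O-].[Li+] | intermediate (not isolated)
8 | tert-butyl 3-[(1R,3S,6R)-1,3-dimethyl-2-oxo-6-(prop-1-en-2-yl)cyclohexyl]propanoate | O=C1[C@@H](C)CC[C@H](C(C)=C)[C@@]1(C)CCC(=O)OC(C)(C)C | intermediate
9 | tert-butyl 3-[(1R,3S,6S)-6-(2-hydroxypropan-2-yl)-1,3-dimethyl-2-oxocyclohexyl]propanoate | O=C1[C@@H](C)CC[C@H](C(C)(C)O)[C@@]1(C)CCC(=O)OC(C)(C)C | intermediate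
10 | tert-butyl 3-[(1R,3S,6S)-6-(2-hydroxypropan-2-yl)-1,3-dimethyl-2-methylidenecyclohexyl]propanoate | C=C1[C@@H](C)CC[C@H](C(C)(C)O)[C@@]1(C)CCC(=O)OC(C)(C)C | intermediate
11 | 2-iodoacetamide | NC(=O)CI | starting material
12 | tert-butyl 3-[(1R,3S,6S)-2-(3-amino-3-oxopropyl)-6-(2-hydroxypropan-2-yl)-2-iodo-1,3-dimethylcyclohexyl]propanoate (C2 epimers) | NC(=O)CCC1(I)[C@@H](C)CC[C@H](C(C)(C)O)[C@@]1(C)CCC(=O)OC(C)(C)C | intermediate (not isolated)
13 | (5S,6R,7S,10S)-6-(3-tert-butoxy-3-oxopropyl)-7-(2-hydroxypropan-2-yl)-6,10-dimethyl-1-oxaspiro[4.5]decan-2-iminium iodide | [NH2+]=C1CC[C@]2(O1)[C@@H](C)CC[C@H](C(C)(C)O)[C@@]2(C)CCC(=O)OC(C)(C)C.[I-] | intermediate (not isolated)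
14 | tert-butyl 3-[(5S,6R,7S,10S)-7-(2-hydroxypropan-2-yl)-6,10-dimethyl-2-oxo-1-oxaspiro[4.5]decan-6-yl]propanoate | O=C1CC[C@]2(O1)[C@@H](C)CC[C@H](C(C)(C)O)[C@@]2(C)CCC(=O)OC(C)(C)C | intermediate
15 | methyl 3-oxopentanoate | CCC(=O)CC(=O)OC | starting material
16 | sodium lithium dianion of methyl 3-oxopentanoate | C[CH-]C([O-])=CC(=O)OC.[Na+].[Li+] | intermediate (not isolated)
17 | methyl 7-[(1S,2R,3S,6S)-2-(3-tert-butoxy-3-oxopropyl)-1-hydroxy-3-(2-hydroxypropan-2-yl)-2,6-dimethylcyclohexyl]-4-methyl-3,5-dioxoheptanoate (C4 epimers) | COC(=O)CC(=O)C(C)C(=O)CC[C@]1(O)[C@@H](C)CC[C@H](C(C)(C)O)[C@@]1(C)CCC(=O)OC(C)(C)C | intermediate (not isolated)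
18 | methyl (4E)-4-[(5S,6R,7S,10S)-6-(3-tert-butoxy-3-oxopropyl)-7-(2-hydroxypropan-2-yl)-6,10-dimethyl-1-oxaspiro[4.5]decan-2-ylidene]-3-oxopentanoate | COC(=O)CC(=O)/C(C)=C1\CC[C@]2(O1)[C@@H](C)CC[C@H](C(C)(C)O)[C@@]2(C)CCC(=O)OC(C)(C)C | intermediate
19 | 1,1-dimethoxypropan-2-one | CC(=O)C(OC)OC | starting material
20 | methyl 2-{(2E)-2-[(5S,6R,7S,10S)-6-(3-tert-butoxy-3-oxopropyl)-7-(2-hydroxypropan-2-yl)-6,10-dimethyl-1-oxaspiro[4.5]decan-2-ylidene]propanoyl}-4,4-dimethoxy-3-methylbut-2-enoate (E/Z mixture at the butenoate) | COC(=O)C(=C(C)C(OC)OC)C(=O)/C(C)=C1\CC[C@]2(O1)[C@@H](C)CC[C@H](C(C)(C)O)[C@@]2(C)CCC(=O)OC(C)(C)C | intermediate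
21 | methyl 2-{(2E)-2-[(5S,6R,7S,10S)-6-(3-tert-butoxy-3-oxopropyl)-7-(2-hydroxypropan-2-yl)-6,10-dimethyl-1-oxaspiro[4.5]decan-2-ylidene]propanoyl}-3-methyl-4-oxobut-2-enoate | COC(=O)C(=C(C)C=O)C(=O)/C(C)=C1\CC[C@]2(O1)[C@@H](C)CC[C@H](C(C)(C)O)[C@@]2(C)CCC(=O)OC(C)(C)C | intermediate (not isolated)
22 | methyl (2S,2'R,3'S,6'S)-2'-(3-tert-butoxy-3-oxopropyl)-3'-(2-hydroxypropan-2-yl)-2',5,6',8-tetramethyl-7-oxo-3,7-dihydrospiro[cyclohepta[b]furan-2,1'-cyclohexane]-6-carboxylate | COC(=O)c1c(C)cc2c(c(C)c1=O)O[C@@]1(C2)[C@@H](C)CC[C@H](C(C)(C)O)[C@@]1(C)CCC(=O)OC(C)(C)C | intermediate (not isolated)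
23 | 3-[(2S,2'R,3'S,6'S)-3'-(2-hydroxypropan-2-yl)-6-(methoxycarbonyl)-2',5,6',8-tetramethyl-7-oxo-3,7-dihydrospiro[cyclohepta[b]furan-2,1'-cyclohexan]-2'-yl]propanoic acid (CNP0448476.1) | COC(=O)c1c(C)cc2c(c(C)c1=O)O[C@@]1(C2)[C@@H](C)CC[C@H](C(C)(C)O)[C@@]1(C)CCC(=O)O | target

**Step count and risks**
Total step count: 9. Longest linear sequence: 9 steps (1 → 23); compounds 6, 11, 15 and 19 are bought.

The three steps most likely to fail are steps 6, 8 and 9.

Step 6 can fail through elimination of the tertiary iodide, capture of the tertiary cation by the free tertiary hydroxyl or the tert-butyl ester carbonyl, or closure on the wrong face. The fallback sets out from 10 and comes back at 14, and makes the C–O bond first by an oxygen electrophile. Epoxidation of 10 with mCPBA (NaHCO3, CH2Cl2, 0 °C), with axial attack anti to the axial methyl, gives the spiro-epoxide tert-butyl 3-[(3S,4R,5S,8S)-5-(2-hydroxypropan-2-yl)-4,8-dimethyl-1-oxaspiro[2.5]octan-4-yl]propanoate F1. Opening F1 at its CH2 with dilithioacetate (AcOH, 2 LiN(i-Pr)2, THF–DMPU, 45 °C) gives the hydroxy acid 3-[(1S,2R,3S,6S)-2-(3-tert-butoxy-3-oxopropyl)-1-hydroxy-3-(2-hydroxypropan-2-yl)-2,6-dimethylcyclohexyl]propanoic acid F2, which lactonises to 14 with catalytic p-TsOH in toluene.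

Step 8 can fail because ketones are poor Knoevenagel partners for β-keto esters and because TiCl4 may attack the acetal, the enol ether or the tertiary alcohol of 18. The fallback sets out from 14 and comes back at 22; it moves the condensation onto the two small building blocks and joins the fragments by acylation. Compounds 15 and 19 are condensed (TiCl4, pyridine, THF, forcing conditions and distillation are possible here) to methyl 2-(1,1-dimethoxypropan-2-ylidene)-3-oxopentanoate F3. Lactone 14 is opened with MeNH(OMe)·HCl and AlMe3 (CH2Cl2, 0 °C) to the Weinreb amide tert-butyl 3-[(1R,2S,3S,6S)-2-hydroxy-6-(2-hydroxypropan-2-yl)-2-{3-[methoxy(methyl)amino]-3-oxopropyl}-1,3-dimethylcyclohexyl]propanoate F4. The kinetic lithium enolate of F3 (LiN(SiMe3)2, 3 equiv, THF, −78 °C) is acylated by F4 to the 1,3-diketone methyl 2-(1,1-dimethoxypropan-2-ylidene)-7-[(1S,2R,3S,6S)-2-(3-tert-butoxy-3-oxopropyl)-1-hydroxy-3-(2-hydroxypropan-2-yl)-2,6-dimethylcyclohexyl]-4-methyl-3,5-dioxoheptanoate F5. The acid conditions of step 9 then close the dihydrofuran and the seven-membered ring to 22, which goes on to 23 in the same flask.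

Step 9 can fail if the γ-carbon of the vinylogous ester is not nucleophilic enough and the enal 21 polymerises instead. The fallback sets out from 14 and comes back at 22; it makes the bond from the dihydrofuran carbon to the future tropone CH by enolate alkylation, closes the ring by an intramolecular Knoevenagel reaction and reaches the tropone by dehydrogenation. Alkylation of the lactone enolate of 14 (LiN(i-Pr)2, 2.2 equiv, THF, −78 °C) with 3-bromo-2-methoxyprop-1-ene gives tert-butyl 3-[(5S,6R,7S,10S)-7-(2-hydroxypropan-2-yl)-3-(2-methoxyprop-2-en-1-yl)-6,10-dimethyl-2-oxo-1-oxaspiro[4.5]decan-6-yl]propanoate F6. Treatment of F6 with dianion 16 as in step 7, then aqueous acid (which also hydrolyses the enol ether to the methyl ketone), gives methyl (4E)-4-[(5S,6R,7S,10S)-6-(3-tert-butoxy-3-oxopropyl)-7-(2-hydroxypropan-2-yl)-6,10-dimethyl-3-(2-oxopropyl)-1-oxaspiro[4.5]decan-2-ylidene]-3-oxopentanoate F7. Piperidinium acetate (PhMe, 60 °C) closes the seven-membered ring to the dihydrotropone methyl (2S,2'R,3'S,6'S)-2'-(3-tert-butoxy-3-oxopropyl)-3'-(2-hydroxypropan-2-yl)-2',5,6',8-tetramethyl-7-oxo-3,3a,4,7-tetrahydrospiro[cyclohepta[b]furan-2,1'-cyclohexane]-6-carboxylate F8, and DDQ (dioxane, rt) dehydrogenates F8 to 22, which is deprotected with TFA as in step 9.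

**Further compounds**
F1 | step 6 | tert-butyl 3-[(3S,4R,5S,8S)-5-(2-hydroxypropan-2-yl)-4,8-dimethyl-1-oxaspiro[2.5]octan-4-yl]propanoate | C1O[C@]12[C@@H](C)CC[C@H](C(C)(C)O)[C@@]2(C)CCC(=O)OC(C)(C)C
F2 | step 6 | 3-[(1S,2R,3S,6S)-2-(3-tert-butoxy-3-oxopropyl)-1-hydroxy-3-(2-hydroxypropan-2-yl)-2,6-dimethylcyclohexyl]propanoic acid | OC(=O)CC[C@]1(O)[C@@H](C)CC[C@H](C(C)(C)O)[C@@]1(C)CCC(=O)OC(C)(C)C
F3 | step 8 | methyl 2-(1,1-dimethoxypropan-2-ylidene)-3-oxopentanoate | CCC(=O)C(=C(C)C(OC)OC)C(=O)OC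
F4 | step 8 | tert-butyl 3-[(1R,2S,3S,6S)-2-hydroxy-6-(2-hydroxypropan-2-yl)-2-{3-[methoxy(methyl)amino]-3-oxopropyl}-1,3-dimethylcyclohexyl]propanoate | CON(C)C(=O)CC[C@]1(O)[C@@H](C)CC[C@H](C(C)(C)O)[C@@]1(C)CCC(=O)OC(C)(C)C
F5 | step 8 | methyl 2-(1,1-dimethoxypropan-2-ylidene)-7-[(1S,2R,3S,6S)-2-(3-tert-butoxy-3-oxopropyl)-1-hydroxy-3-(2-hydroxypropan-2-yl)-2,6-dimethylcyclohexyl]-4-methyl-3,5-dioxoheptanoate | COC(=O)C(=C(C)C(OC)OC)C(=O)C(C)C(=O)CC[C@]1(O)[C@@H](C)CC[C@H](C(C)(C)O)[C@@]1(C)CCC(=O)OC(C)(C)C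
F6 | step 9 | tert-butyl 3-[(5S,6R,7S,10S)-7-(2-hydroxypropan-2-yl)-3-(2-methoxyprop-2-en-1-yl)-6,10-dimethyl-2-oxo-1-oxaspiro[4.5]decan-6-yl]propanoate (C3 epimers) | COC(=C)CC1C[C@]2(OC1=O)[C@@H](C)CC[C@H](C(C)(C)O)[C@@]2(C)CCC(=O)OC(C)(C)C
F7 | step 9 | methyl (4E)-4-[(5S,6R,7S,10S)-6-(3-tert-butoxy-3-oxopropyl)-7-(2-hydroxypropan-2-yl)-6,10-dimethyl-3-(2-oxopropyl)-1-oxaspiro[4.5]decan-2-ylidene]-3-oxopentanoate | COC(=O)CC(=O)/C(C)=C1\C(CC(C)=O)C[C@]2(O1)[C@@H](C)CC[C@H](C(C)(C)O)[C@@]2(C)CCC(=O)OC(C)(C)C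
F8 | step 9 | methyl (2S,2'R,3'S,6'S)-2'-(3-tert-butoxy-3-oxopropyl)-3'-(2-hydroxypropan-2-yl)-2',5,6',8-tetramethyl-7-oxo-3,3a,4,7-tetrahydrospiro[cyclohepta[b]furan-2,1'-cyclohexane]-6-carboxylate (C3a epimers) | COC(=O)C1=C(C)CC2C[C@]3(OC2=C(C)C1=O)[C@@H](C)CC[C@H](C(C)(C)O)[C@@]3(C)CCC(=O)OC(C)(C)C
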